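I decided that anyone repeating this flask should watch dissolved substrate against its own ceiling, not product.

| flask | solid substrate | partner | protic impurity | remark | time |
|---|---|---|---|---|---|
| noon | 0.22 M | 0.33 M | 2.2 mM | run made earlier |  |
| dawn | 0.22 M | 0.33 M | 8.8 mM | run made earlier |  |
| spring | 0.22 M | 0.66 M | 4.4 mM | run made earlier |  |
| flask | 0.22 M | 0.330 M | 4.40 mM |  | 2.5 min |

| run | time / min | product / % | dissolved substrate / % |
|---|---|---|---|
| noon | 0.250 | 0.5 | 11.7 |
| noon | 0.417 | 1.6 | 17.5 |
| noon | 0.667 | 4.2 | 24.2 |
| noon | 1.00 | 8.7 | 30.8 |
| noon | 2.00 | 18.3 | 41.5 |
| noon | 3.00 | 24.4 | 48.8 |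
| dawn | 0.500 | 3.6 | 19.7 |
| dawn | 1.00 | 7.6 | 31.6 |
| dawn | 1.50 | 13.2 | 38.4 |
| dawn | 2.00 | 17.7 | 42.7 |
| dawn | 2.50 | 20.5 | 46.8 |
| dawn | 3.00 | 23.4 | 48.2 |
| spring | 0.250 | 2.6 | 11.5 |
| spring | 0.417 | 4.2 | 15.7 |
| spring | 0.833 | 10.9 | 24.7 |
| spring | 1.50 | 23.7 | 32.4 |
| spring | 3.00 | 42.7 | 43.2 |

(readings scatter by 0.5 percentage points)

- maple: doubling the solubility of the solid substrate, all else as stated
- elm: doubling the dissolution coefficient of the solid substrate, all else as stated
- oak: doubling the amount of partner, all else as stated

1. the product standing at 2.5 min, as a percentage of the solid substrate charged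
2. concentration of dissolved substrate in solution at 15 s, in percent of saturation
3. the change that raises the amount of product at 2.5 min, in percent of the solid substrate charged most ("none" if none brings more than 2 percentage points) (maple / elm / oak / none)
4. amount of product at 2.5 min, in percent of the solid substrate charged, after maple

- solid substrate is a solid; its amount is given per volume of the solution
- the analysis behind the earlier runs scatters by 0.5 percentage points, standard deviation
- at the start none of the solid substrate is in solution
- dissolved substrate means what is dissolved; the solid is not counted in it

One thing looked wrong. At 3.00 min the spring run held dissolved substrate and product together at 85.9% of the charge, yet the noon run pointed to a solution that holds far less. I took the rise of that sum per minute as the flux out of the solid and read it twice in the noon run: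

early: flux 0.413 /min at dissolved fraction 0.146

late: flux 0.134 /min at dissolved fraction 0.452

slope: 0.914 /min

flux reaches zero at: 0.598

I froze that line. Its end point is the ceiling, the fraction of the charge at which dissolved substrate saturates the solution (the solubility). The spring sum stands above it, so the ceiling holds for dissolved substrate, and product stands outside it. As a check, the spring run rose 0.199 /min late on, and the line gives 0.201 /min.

At 15 s the noon reading over the ceiling gave me 19.6% of saturation for this flask. Averaging noon and dawn gave 20.9% of product. Oak is the spring recipe, which reads 0.364 at 2.5 min. I reckoned no product for maple, only an estimate of its rank. Maple lifts the ceiling to 1.20, and on the frozen line that doubles the sum of dissolved substrate and product while solid lasts. The dawn sum at 2.5 min doubled comes to 1.35, above the charge, so by this estimate maple's doubling gives out before 2.5 min, while oak doubles the partner from the start; on that ground I put maple behind oak.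

The forecast gave 21%, 19.5%, oak and 34%, holding that “flux against dissolved substrate is one straight line across all runs”.

The flask gave 21.5% of product. At 15 s its dissolved substrate stood at 20.0% of saturation. The best change was oak, worth 16 percentage points against 12 points for maple, which reached 33.9%.

    solid substrate ⇌ dissolved substrate, rate k1*(cs1 - [dissolved substrate]) while solid is left; crystals form when [dissolved substrate] > cs1 (solubility = 0.130 M, k = 0.0160 /s)
    dissolved substrate + partner ⇌ product (K = 2.30 /M, k = 0.0310 /M/s)
    partner + protic impurity → quenched reagent (k = 0.900 /M/s)

At 25.0 min this flask held 59.1% dissolved beside 6.84% of solid, which is 98.8% of my ceiling. The neighbour with 0.56 M of partner held 41.4% dissolved and 33.3% product at 2.50 min, so its dissolved substrate stood at 69.2% of the ceiling.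

The data come from a simulation for substances that don't exist; scatter was added.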